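(Its constants were set for the occasion; the rest is arithmetic.)

The constants are best read as lifetimes: while a cycle of one loop runs steadily, each form of the catalyst holds a share equal to its waiting time over the time of a whole turn.

starting material 0.20 mM; partner 0.950 equiv; free catalyst 2.5 mol%

    starting material + free catalyst ⇌ catalyst intermediate A (K1 = 12000 M⁻¹, k1 = 1.2 × 10⁵ M⁻¹ s⁻¹)
    catalyst intermediate A → catalyst intermediate B (k2 = 1.9 s⁻¹)
    partner + catalyst intermediate B → catalyst intermediate C (k3 = 1.2 × 10⁶ M⁻¹ s⁻¹)
    catalyst intermediate C → released group + catalyst intermediate D (k4 = 0.95 s⁻¹)
    catalyst intermediate D → catalyst intermediate E (k5 = 1.9 s⁻¹)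
    catalyst intermediate E → free catalyst + target (k6 = 42 s⁻¹)
    2 partner → self-condensation product (k7 = 120 M⁻¹ s⁻¹)

- the form that holds most of the catalyst when 50% of the starting material are converted (catalyst intermediate B / free catalyst / catalyst intermediate E / catalyst intermediate D / catalyst intermediate A / catalyst intermediate C)
- its share of the catalyst then
- apparent order in free catalyst when 50% of the starting material are converted (percent change of the rate of making target for one percent more free catalyst charged)

Take the flask at the asked conversion and give each form its wait per turn. Free catalyst's wait counts the returns from catalyst intermediate A.

free catalyst: 0.522 s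
catalyst intermediate A: 0.526 s
catalyst intermediate C: 1.05 s
catalyst intermediate D: 0.526 s
catalyst intermediate E: 0.0238 s

These add up to the turn time without the wait for partner, 2.65 s. Catalyst intermediate C has the longest of these waits, so it is my resting state as long as catalyst intermediate B waits less than it does.

From above, a wait of nothing in catalyst intermediate B gives C a share of 39.7%.

To tighten this, count turns. Your flask needs 20.0 turns per catalyst, about 53.0 s, while self-condensation's first half-life is 21.9 s. Self-condensation by itself leaves about 29.3% of the partner, so B waits at least about 0.0150 s and the ceiling becomes about 39.5%.

From below, the turnover needs about 52.6% of the partner charge, more than the 29.3% that self-condensation by itself leaves, so the two losses counted apart overrun the charge and give no floor. I can say that B ties C when partner stands at 0.417% of its charge, and above that C keeps at least 28.4%.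

The forecast, catalyst intermediate C at 37% with order 1.2, lies inside this bracket and says that “self-condensation eats most of the partner”.

The flask gives catalyst intermediate C at 37.4%, with order 1.3. Catalyst intermediate B then holds 5.10%, and partner reads 3.95% of its charge at 0.800 min. Catalyst charged over the turn time gives 0.113 mM min⁻¹, and the reading of 0.108 mM min⁻¹ falls below it by 4.88%. By 4.00 min partner reads 0%, catalyst intermediate B holds 100%, and target stands at 52.2%.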